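**Plan**
- Retrosynthesis first cuts the 4'-O–geranyl ether bond. A C5 chlorine and O-protecting groups are then put back, and O1–C8a and C4–C4a of ring C are cut together. Last come the carbinol C–H and the C3–ester carbon bond of the C2–C3–C4 chain.
- Enabling feature: ring A is fused to ring C through two adjacent carbons, C8a carrying O1 and C4a carrying the C4 carbonyl. This ortho oxygen/acyl pair is what an aryne leaves after inserting between the alkoxide and the ester of an O1–C2–C3–C4 chain.
- Forward order: rings A and B are bought. The chain is built on ring B (Claisen condensation, ketone reduction, O-silylation). Ring A is turned into an o-silylaryl triflate. Ring C closes when the two halves are joined.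
- After ring closure, hydrogenolysis removes C5–Cl and the benzyl group together, the geranyl chain is attached at 4'-O, and the 7-O acetal is removed. The terpene comes last because palladium hydride and zerovalent palladium attack allylic aryl ethers and alkenes.
- Stereochemistry: C2 is set by catalyst-controlled transfer hydrogenation of the β-keto ester, and its C–O bond is never broken afterwards. The E-alkene is bought with geraniol.

Key step: step 7

Assumption: the single stereocentre of the target is read from the SMILES as (2S); flavanone numbering (O1, C2–C4, C4a, C5–C8, C8a, primed ring B) is used throughout; 1, 5 and 18 are taken as catalogue chemicals.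

**Step 1**
Reactants: 1 4'-(benzyloxy)acetophenone
Product: 2 methyl 3-[4-(benzyloxy)phenyl]-3-oxopropanoate
Conditions: NaH, (MeO)2CO, THF, reflux; aq. HCl
Reagents that add atoms: dimethyl carbonate COC(=O)OC
Why: Crossed Claisen condensation, in which the sodium enolate of the methyl ketone is C-acylated by the non-enolisable carbonate and deprotonation of the β-keto ester drives the equilibrium, the benzyl ether being inert to NaH.

**Step 2**
Reactants: 2 methyl 3-[4-(benzyloxy)phenyl]-3-oxopropanoate
Product: 3 methyl (3S)-3-[4-(benzyloxy)phenyl]-3-hydroxypropanoate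
Conditions: RuCl[(S,S)-TsDPEN](p-cymene) (1 mol%), HCO2H–Et3N (5:2 azeotrope), CH2Cl2, 30 °C
Reagents that add atoms: none
Why: Noyori–Ikariya asymmetric transfer hydrogenation, in which the (S,S)-diamine ligand and the CH/π contact between p-cymene and the aryl ring place hydride on the Re face of the aryl ketone and should give the (S)-carbinol, as with other benzoylacetates.

**Step 3**
Reactants: 3 methyl (3S)-3-[4-(benzyloxy)phenyl]-3-hydroxypropanoate
Product: 4 methyl (3S)-3-[4-(benzyloxy)phenyl]-3-[(trimethylsilyl)oxy]propanoate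
Conditions: TMSCl, imidazole, CH2Cl2, 0 °C
Reagents that add atoms: chlorotrimethylsilane C[Si](C)(C)Cl
Why: Standard O-silylation of a secondary alcohol under conditions too mild for β-elimination, giving a proton-free store of the alkoxide needed in step 7 without touching the stereocentre.

**Step 4**
Reactants: 5 5-chlororesorcinol
Product: 6 4-bromo-5-chlorobenzene-1,3-diol
Conditions: NBS (1.0 equiv), MeCN, −20 → 0 °C
Reagents that add atoms: N-bromosuccinimide O=C1CCC(=O)N1Br
Why: Electrophilic aromatic bromination of a resorcinol favours C4 (para to one hydroxyl, ortho to the other) over the doubly flanked C2, which puts the halogen handle exactly between a hydroxyl and chlorine, whereas a directed lithiation would favour the site between the two oxygens.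

**Step 5**
Reactants: 6 4-bromo-5-chlorobenzene-1,3-diol
Product: 11 3-chloro-5-hydroxy-2-(trimethylsilyl)phenyl trifluoromethanesulfonate, via bis(trimethylsilyl) ether 7 (not isolated), via aryllithium 8 (not isolated), via lithium phenolate 9 (not isolated), via silyloxy triflate 10 (not isolated)
Conditions: HMDS, THF, 70 °C, evaporate; n-BuLi, THF, −100 → −80 °C; Tf2O, −100 → −78 °C; aq. citric acid, THF, rt
Reagents that add atoms: hexamethyldisilazane C[Si](C)(C)N[Si](C)(C)C; trifluoromethanesulfonic anhydride O=S(=O)(OS(=O)(=O)C(F)(F)F)C(F)(F)F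
Why: O-silylation, bromine–lithium exchange, retro-Brook (1,3 O→C) silyl migration and triflation is the standard route from o-bromophenols to o-silylaryl triflates; only the silyloxy group ortho to lithium can deliver silicon, so the two oxygens are distinguished without a selective protection, and below −80 °C the migration should outrun loss of LiCl from 8.

**Step 6**
Reactants: 11 3-chloro-5-hydroxy-2-(trimethylsilyl)phenyl trifluoromethanesulfonate
Product: 12 3-chloro-5-(methoxymethoxy)-2-(trimethylsilyl)phenyl trifluoromethanesulfonate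
Conditions: MOMCl, iPr2NEt, CH2Cl2, 0 °C → rt
Reagents that add atoms: chloromethyl methyl ether COCCl
Why: Routine O-alkylation of a phenol to its methoxymethyl acetal under amine base, with no fluoride or hard oxyanion present to disturb the silyl/triflate pair, and giving a group that withstands fluoride, alkoxide and hydrogenolysis.

**Step 7**
Reactants: 4 methyl (3S)-3-[4-(benzyloxy)phenyl]-3-[(trimethylsilyl)oxy]propanoate; 12 3-chloro-5-(methoxymethoxy)-2-(trimethylsilyl)phenyl trifluoromethanesulfonate
Product: 16 (2S)-2-[4-(benzyloxy)phenyl]-5-chloro-7-(methoxymethoxy)-2,3-dihydro-4H-chromen-4-one, via aryne 13 (not isolated), via caesium alkoxide 14 (not isolated), via aryl anion 15 (not isolated)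
Conditions: CsF, 18-crown-6, 4 Å MS, THF, 0 °C → rt, slow addition of 12 (1.5 equiv); pH 7 phosphate buffer
Reagents that add atoms: none
Why: Proposed new method: fluoride strips the C-silyl group of 12 and triflate leaves to give the strained aryne 13, fluoride (and later the released methoxide) unmasks silyl ether 4 to alkoxide 14, 14 adds to the aryne carbon that becomes C8a, and aryl anion 15 attacks the methyl ester and expels methoxide, so that O1–C8a and C4–C4a form in one operation. The closest known reaction type is the fluoride-triggered annulation of o-silylaryl triflates with salicylate esters to xanthones, where a phenoxide plays the part that a secondary aliphatic alkoxide has to play here. Ring C closes by 6-exo-trig acylation, the carbanion at C4a reaching the ester carbon through C8a, O1, C2 and C3. No stereocentre is made: the carbinol C–O bond of 4 is never broken, so the (3S) centre becomes (2S)-C2 with retention. The selectivity required is the direction of addition to the unsymmetrical aryne, and the chlorine next to the triple bond secures it, since its inductive pull distorts 13 so that the remote carbon is attacked and the charge builds up beside chlorine, whereas the 7-alkoxy group alone would give no useful bias. Feeding the alkoxide from a silyl ether keeps the medium free of O–H protons that would quench 15 before acylation, and the liberated methoxide is capped as MeOSiMe3 while it releases the next alkoxide, which holds the basicity low and protects the flavanone from E1cB opening of ring C.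

**Step 8**
Reactants: 16 (2S)-2-[4-(benzyloxy)phenyl]-5-chloro-7-(methoxymethoxy)-2,3-dihydro-4H-chromen-4-one
Product: 17 (2S)-2-(4-hydroxyphenyl)-7-(methoxymethoxy)-2,3-dihydro-4H-chromen-4-one
Conditions: H2 (1 atm), 10% Pd/C, NaOAc, EtOAc–EtOH, rt
Reagents that add atoms: none
Why: Heterogeneous hydrogenolysis cleaves the benzyl aryl ether and, with acetate taking up HCl, the ketone-activated C5–Cl bond in the same operation, while the acetal, the donor-substituted aryl ketone and C2 should be untouched at 1 atm and acetate is too weak a base to form the 4'-phenoxide.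

**Step 9**
Reactants: 17 (2S)-2-(4-hydroxyphenyl)-7-(methoxymethoxy)-2,3-dihydro-4H-chromen-4-one; 18 geraniol
Product: 19 (2S)-2-(4-{[(2E)-3,7-dimethylocta-2,6-dien-1-yl]oxy}phenyl)-7-(methoxymethoxy)-2,3-dihydro-4H-chromen-4-one
Conditions: PPh3, DIAD (added last, slowly), THF, 0 °C → rt
Reagents that add atoms: none
Why: Mitsunobu etherification, in which the primary allylic alcohol is activated as its oxyphosphonium salt and displaced by the only free phenol in an SN2 manner with the E-alkene intact, under near-neutral conditions where the phenoxide exists only as a short-lived ion pair, so ring C should not open and C2 should hold.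

**Step 10**
Reactants: 19 (2S)-2-(4-{[(2E)-3,7-dimethylocta-2,6-dien-1-yl]oxy}phenyl)-7-(methoxymethoxy)-2,3-dihydro-4H-chromen-4-one
Product: 21 (2S)-2-(4-{[(2E)-3,7-dimethylocta-2,6-dien-1-yl]oxy}phenyl)-7-hydroxy-2,3-dihydro-4H-chromen-4-one, via aryl trimethylsilyl ether 20 (not isolated)
Conditions: TMSOTf, 2,2'-bipyridyl, MeCN, 0 °C → rt; then H2O
Reagents that add atoms: none
Why: Silyl triflate/bipyridyl cleavage of an aromatic methoxymethyl ether converts the acetal into aryl silyl ether 20 and an N-(methoxymethyl)bipyridinium salt, both hydrolysed by water, in a medium without free Brønsted acid or base, so the geranyl ether, both alkenes and C2 should survive.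

**Compound list**
1 | 4'-(benzyloxy)acetophenone | CC(=O)c1ccc(OCc2ccccc2)cc1 | starting material
2 | methyl 3-[4-(benzyloxy)phenyl]-3-oxopropanoate | COC(=O)CC(=O)c1ccc(OCc2ccccc2)cc1 | intermediate
3 | methyl (3S)-3-[4-(benzyloxy)phenyl]-3-hydroxypropanoate | COC(=O)C[C@H](O)c1ccc(OCc2ccccc2)cc1 | intermediate
4 | methyl (3S)-3-[4-(benzyloxy)phenyl]-3-[(trimethylsilyl)oxy]propanoate | COC(=O)C[C@H](O[Si](C)(C)C)c1ccc(OCc2ccccc2)cc1 | intermediate
5 | 5-chlororesorcinol | Oc1cc(O)cc(Cl)c1 | starting material
6 | 4-bromo-5-chlorobenzene-1,3-diol | Oc1cc(O)c(Br)c(Cl)c1 | intermediate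
7 | 4-bromo-5-chloro-1,3-bis[(trimethylsilyl)oxy]benzene | C[Si](C)(C)Oc1cc(O[Si](C)(C)C)c(Br)c(Cl)c1 | intermediate
8 | 2-chloro-4,6-bis[(trimethylsilyl)oxy]phenyllithium | [Li]c1c(Cl)cc(O[Si](C)(C)C)cc1O[Si](C)(C)C | intermediate
9 | lithium 3-chloro-2-(trimethylsilyl)-5-[(trimethylsilyl)oxy]phenolate | [Li+].[O-]c1cc(O[Si](C)(C)C)cc(Cl)c1[Si](C)(C)C | intermediate
10 | 3-chloro-2-(trimethylsilyl)-5-[(trimethylsilyl)oxy]phenyl trifluoromethanesulfonate | C[Si](C)(C)Oc1cc(Cl)c([Si](C)(C)C)c(OS(=O)(=O)C(F)(F)F)c1 | intermediate
11 | 3-chloro-5-hydroxy-2-(trimethylsilyl)phenyl trifluoromethanesulfonate | Oc1cc(Cl)c([Si](C)(C)C)c(OS(=O)(=O)C(F)(F)F)c1 | intermediate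
12 | 3-chloro-5-(methoxymethoxy)-2-(trimethylsilyl)phenyl trifluoromethanesulfonate | COCOc1cc(Cl)c([Si](C)(C)C)c(OS(=O)(=O)C(F)(F)F)c1 | intermediate
13 | 3-chloro-5-(methoxymethoxy)benzyne (1-chloro-5-(methoxymethoxy)-2,3-didehydrobenzene) | COCOC1=CC#CC(Cl)=C1 | intermediate
14 | caesium (1S)-1-[4-(benzyloxy)phenyl]-3-methoxy-3-oxopropan-1-olate | [Cs+].COC(=O)C[C@H]([O-])c1ccc(OCc2ccccc2)cc1 | intermediate
15 | methyl (3S)-3-[4-(benzyloxy)phenyl]-3-[2-caesio-3-chloro-5-(methoxymethoxy)phenoxy]propanoate | [Cs+].COC(=O)C[C@H](Oc1cc(OCOC)cc(Cl)[c-]1)c1ccc(OCc2ccccc2)cc1 | intermediate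
16 | (2S)-4'-(benzyloxy)-5-chloro-7-(methoxymethoxy)flavanone | c1ccccc1COc1ccc([C@@H]2CC(=O)c3c(Cl)cc(OCOC)cc3O2)cc1 | intermediate
17 | (2S)-4'-hydroxy-7-(methoxymethoxy)flavanone | Oc1ccc([C@@H]2CC(=O)c3ccc(OCOC)cc3O2)cc1 | intermediate
18 | geraniol, (2E)-3,7-dimethylocta-2,6-dien-1-ol | CC(C)=CCC/C(C)=C/CO | starting material
19 | (2S)-4'-(geranyloxy)-7-(methoxymethoxy)flavanone | CC(C)=CCC/C(C)=C/COc1ccc([C@@H]2CC(=O)c3ccc(OCOC)cc3O2)cc1 | intermediate
20 | (2S)-4'-(geranyloxy)-7-[(trimethylsilyl)oxy]flavanone | CC(C)=CCC/C(C)=C/COc1ccc([C@@H]2CC(=O)c3ccc(O[Si](C)(C)C)cc3O2)cc1 | intermediate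
21 | (2S)-4'-(geranyloxy)-7-hydroxyflavanone (CNP0302343.1) | CC(C)=CCC/C(C)=C/COc1ccc([C@@H]2CC(=O)c3ccc(O)cc3O2)cc1 | target

**Step count**
Total steps: 10. Longest linear sequence: 7 steps (steps 4, 5, 6, 7, 8, 9, 10 from 5; the branch from 1 through steps 1, 2, 3 is equally long).

**Steps most likely to fail**

**1. Step 7.**
- What may go wrong:
  - The aryl anion may take a proton, including the C3–H of its own chain, before it acylates.
  - The alkoxide may fragment by retro-aldol cleavage or eliminate to the cinnamate.
  - The o-chloroaryl anion may lose chloride.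
  - The alkoxide may add to the aryne in the wrong direction.
  - Residual base may open ring C and erode the configuration at C2.
- Fallback (known chemistry, from 2 back to 17): O1–C2 is made by substitution and C4–C4a by a separate aryllithium acylation. Transfer hydrogenation of 2 with the enantiomeric catalyst RuCl[(R,R)-TsDPEN](p-cymene) gives methyl (3R)-3-[4-(benzyloxy)phenyl]-3-hydroxypropanoate F1. MeNH(OMe)·HCl and iPrMgCl in THF convert it into (3R)-3-[4-(benzyloxy)phenyl]-3-hydroxy-N-methoxy-N-methylpropanamide F2, whose lower C–H acidity disfavours elimination. 4-Bromoresorcinol is mono-protected (MOMCl, iPr2NEt) at the less hindered hydroxyl para to bromine to give 2-bromo-5-(methoxymethoxy)phenol F3. Mitsunobu coupling of F2 with F3 (PPh3, DIAD, toluene, 0 °C) proceeds with inversion to (3S)-3-[4-(benzyloxy)phenyl]-3-[2-bromo-5-(methoxymethoxy)phenoxy]-N-methoxy-N-methylpropanamide F4. Bromine–lithium exchange (n-BuLi, THF, −78 °C) with Parham cyclisation onto the amide gives (2S)-4'-(benzyloxy)-7-(methoxymethoxy)flavanone F5. F5 carries no chlorine and is debenzylated under the conditions of step 8 to 17.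

**2. Step 9.**
- What may go wrong: the transient 4'-phenoxide may push out O1 through a quinone methide, or ring C may open by E1cB, either of which erodes C2. Some SN2' capture at the tertiary allylic carbon is also possible.
- Fallback (from 17 back to 19): the ketone is taken out of play during the alkylation. NaBH4 in THF–EtOH at −10 °C reduces 17 from the axial side to (2S,4S)-2-(4-hydroxyphenyl)-7-(methoxymethoxy)chroman-4-ol F6. In F6, O1 is a poorer leaving group and no enolate can form. Williamson alkylation of the phenol with geranyl bromide and K2CO3 in acetone at rt gives (2S,4S)-2-[4-(geranyloxy)phenyl]-7-(methoxymethoxy)chroman-4-ol F7. Dess–Martin periodinane with NaHCO3 in CH2Cl2 re-oxidises the benzylic alcohol to 19.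

**3. Step 10.**
- What may go wrong: the silyl Lewis acid may ionise or cyclise the geranyl ether, or activate the carbonyl and open ring C, during acetal cleavage.
- Fallback (from 16 back to 21): the acetal is exchanged for a silyl ether while no terpene is present, since a silyl ether could not have passed through the fluoride of step 7. Catalytic HCl in MeOH at 40 °C gives (2S)-4'-(benzyloxy)-5-chloro-7-hydroxyflavanone F8. TIPSCl and imidazole in CH2Cl2 give (2S)-4'-(benzyloxy)-5-chloro-7-[(triisopropylsilyl)oxy]flavanone F9. H2, Pd/C and NaOAc in EtOAc give (2S)-4'-hydroxy-7-[(triisopropylsilyl)oxy]flavanone F10. Mitsunobu coupling with 18 gives (2S)-4'-(geranyloxy)-7-[(triisopropylsilyl)oxy]flavanone F11. TBAF buffered with AcOH in THF at 0 °C releases 21 without acid.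

**Further compounds**
F1 | step 7 | methyl (3R)-3-[4-(benzyloxy)phenyl]-3-hydroxypropanoate | COC(=O)C[C@@H](O)c1ccc(OCc2ccccc2)cc1
F2 | step 7 | (3R)-3-[4-(benzyloxy)phenyl]-3-hydroxy-N-methoxy-N-methylpropanamide | CON(C)C(=O)C[C@@H](O)c1ccc(OCc2ccccc2)cc1
F3 | step 7 | 2-bromo-5-(methoxymethoxy)phenol | COCOc1ccc(Br)c(O)c1
F4 | step 7 | (3S)-3-[4-(benzyloxy)phenyl]-3-[2-bromo-5-(methoxymethoxy)phenoxy]-N-methoxy-N-methylpropanamide | CON(C)C(=O)C[C@H](Oc1cc(OCOC)ccc1Br)c1ccc(OCc2ccccc2)cc1
F5 | step 7 | (2S)-4'-(benzyloxy)-7-(methoxymethoxy)flavanone | c1ccccc1COc1ccc([C@@H]2CC(=O)c3ccc(OCOC)cc3O2)cc1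
F6 | step 9 | (2S,4S)-2-(4-hydroxyphenyl)-7-(methoxymethoxy)chroman-4-ol | Oc1ccc([C@@H]2C[C@H](O)c3ccc(OCOC)cc3O2)cc1
F7 | step 9 | (2S,4S)-2-[4-(geranyloxy)phenyl]-7-(methoxymethoxy)chroman-4-ol | CC(C)=CCC/C(C)=C/COc1ccc([C@@H]2C[C@H](O)c3ccc(OCOC)cc3O2)cc1
F8 | step 10 | (2S)-4'-(benzyloxy)-5-chloro-7-hydroxyflavanone | c1ccccc1COc1ccc([C@@H]2CC(=O)c3c(Cl)cc(O)cc3O2)cc1
F9 | step 10 | (2S)-4'-(benzyloxy)-5-chloro-7-[(triisopropylsilyl)oxy]flavanone | c1ccccc1COc1ccc([C@@H]2CC(=O)c3c(Cl)cc(O[Si](C(C)C)(C(C)C)C(C)C)cc3O2)cc1
F10 | step 10 | (2S)-4'-hydroxy-7-[(triisopropylsilyl)oxy]flavanone | Oc1ccc([C@@H]2CC(=O)c3ccc(O[Si](C(C)C)(C(C)C)C(C)C)cc3O2)cc1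
F11 | step 10 | (2S)-4'-(geranyloxy)-7-[(triisopropylsilyl)oxy]flavanone | CC(C)=CCC/C(C)=C/COc1ccc([C@@H]2CC(=O)c3ccc(O[Si](C(C)C)(C(C)C)C(C)C)cc3O2)cc1
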